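**Retrosynthetic overview**
1. Target ⇐ cross-metathesis of a terminal-alkene acid with methyl vinyl ketone (installs the E-enone last).
2. C3–CH2CO2H and C6–Et ⇐ two successive axial substitutions on peroxycarbenium ions of a 3-methoxy-1,2-dioxan-6-ol; the C4 ethyl group anchors the chair for both.
3. The 1,2-dioxane (the only ring made) ⇐ cobalt/O2 oxidative ring expansion of a 2-methoxycyclobutanol (C6–C3 bond cleaved, O2 inserted).
4. Cyclobutanol ⇐ C7–C12 alkyllithium + (2R,3S)-3-ethyl-2-methoxycyclobutanone, made by desymmetrising enolisation and Rubottom oxidation of 3-ethylcyclobutanone.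
5. Side chain ⇐ copper-catalysed SN2′ allylic alkylation of (E)-1-bromopent-2-ene by the Grignard reagent from (R)-3-bromo-2-methylpropan-1-ol.

Assumption: 3-ethylcyclobutan-1-one is taken as a commercially available building block.
Locants C1–C14 used below are those of the target chain (C1 = CO2H; C3 and C6 = the two peroxide-bearing ring carbons).

**Step 1**
Reactants: 1 (R)-3-bromo-2-methylpropan-1-ol
Product: 2 (R)-(3-bromo-2-methylpropoxy)triethylsilane
Conditions: Et3SiCl, imidazole, CH2Cl2, 0 °C to rt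
Reagents that add atoms: chlorotriethylsilane, CC[Si](Cl)(CC)CC
Why: Imidazole-mediated silylation masks the hydroxyl so the bromide can be converted into a Grignard reagent; the C8 stereocentre comes from the chiral pool and is not touched.

**Step 2**
Reactants: 2 (R)-(3-bromo-2-methylpropoxy)triethylsilane; 3 (E)-1-bromopent-2-ene
Product: 6 (2S,4S)-4-ethyl-2-methylhex-5-en-1-ol, via Grignard reagent 4 (not isolated), via triethylsilyl ether 5 (not isolated)
Conditions: Mg, Et2O, reflux; then 3, CuBr·SMe2 (3 mol %), Taniaphos C43H39FeNP2 (4 mol %, the enantiomer that gives 4S), CH2Cl2, −78 °C; then 1 M HCl, MeOH, rt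
Reagents that add atoms: none
Why: Copper-catalysed asymmetric allylic alkylation (SN2′) of the allyl bromide by the alkyl Grignard reagent gives the branched terminal alkene, the chiral diphosphine setting the new C10 centre (4S) under catalyst control regardless of the remote C8 centre, and acidic methanol removes the silyl group during work-up.

**Step 3**
Reactants: 6 (2S,4S)-4-ethyl-2-methylhex-5-en-1-ol
Product: 7 (3S,5S)-3-ethyl-6-iodo-5-methylhex-1-ene
Conditions: PPh3, I2, imidazole, CH2Cl2, 0 °C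
Reagents that add atoms: iodine, [I][I]
Why: Appel-type iodination of the primary alcohol, which leaves both stereocentres and the alkene unchanged.

**Step 4**
Reactants: 8 3-ethylcyclobutan-1-one
Product: 11 (2R,3S)-3-ethyl-2-hydroxycyclobutan-1-one, via silyl enol ether 9 (not isolated), via silyloxy ketone 10 (not isolated)
Conditions: LiN[(R)-CH(CH3)Ph]2, Me3SiCl, THF, −100 °C; then dimethyldioxirane, acetone/CH2Cl2, −40 °C; then MeOH, citric acid (cat.), 0 °C
Reagents that add atoms: dimethyldioxirane, CC1(C)OO1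
Why: Enantiotopic-proton-selective deprotonation of the prochiral ketone by the C2-symmetric chiral lithium amide with in situ silylation (desymmetrisation) fixes the ethyl-bearing carbon (later C4) as S (the antipodal amide gives the antipode), and Rubottom oxidation by the dioxirane adds oxygen anti to the ethyl group to give the trans α-ketol, whose carbinol centre is erased later.

**Step 5**
Reactants: 11 (2R,3S)-3-ethyl-2-hydroxycyclobutan-1-one
Product: 12 (2R,3S)-3-ethyl-2-methoxycyclobutan-1-one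
Conditions: MeI, Ag2O, 4 Å molecular sieves, CH2Cl2, rt, dark
Reagents that add atoms: iodomethane, IC
Why: Purdie methylation etherifies the α-ketol under neutral conditions, so the strained hydroxy ketone neither ring-contracts nor epimerises at the ethyl-bearing carbon (which is not enolisable).

**Step 6**
Reactants: 7 (3S,5S)-3-ethyl-6-iodo-5-methylhex-1-ene; 12 (2R,3S)-3-ethyl-2-methoxycyclobutan-1-one
Product: 14 (2R,3S)-3-ethyl-1-[(2S,4S)-4-ethyl-2-methylhex-5-en-1-yl]-2-methoxycyclobutan-1-ol (both C1 epimers), via alkyllithium 13 (not isolated)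
Conditions: 7, t-BuLi (2.1 equiv), Et2O/pentane, −78 °C; then 12, −78 °C; then H2O
Reagents that add atoms: none
Why: Iodine–lithium exchange at −78 °C (where the 5-hexenyllithium does not cyclise) and 1,2-addition to the electrophilic cyclobutanone join the two fragments; the new carbinol centre forms as a mixture, which does not matter because it becomes a ketone carbon in the next step.

**Step 7**
Reactants: 14 (2R,3S)-3-ethyl-1-[(2S,4S)-4-ethyl-2-methylhex-5-en-1-yl]-2-methoxycyclobutan-1-ol
Product: 16 (4S)-4-ethyl-6-[(2S,4S)-4-ethyl-2-methylhex-5-en-1-yl]-3-methoxy-1,2-dioxan-6-ol (epimers at C3 and C6), via hydroperoxy ketone 15 (not isolated)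
Conditions: Co(acac)2 (10 mol %), O2 (1 atm), ClCH2CH2Cl, 40 °C
Reagents that add atoms: dioxygen, O=O
Why: Cobalt-catalysed aerobic oxidative ring expansion of a cyclobutanol: the alkoxyl radical undergoes strain-driven β-scission of the C6–C3 bond towards the methoxy-stabilised carbon radical, O2 is captured there, and the resulting hydroperoxide closes onto the freed ketone to give the six-membered peroxy hemiketal; C4 is untouched, and the two acetal centres need no control because both are ionised later.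

**Step 8**
Reactants: 16 (4S)-4-ethyl-6-[(2S,4S)-4-ethyl-2-methylhex-5-en-1-yl]-3-methoxy-1,2-dioxan-6-ol
Product: 19 (4S,6R)-4,6-diethyl-6-[(2S,4S)-4-ethyl-2-methylhex-5-en-1-yl]-3-methoxy-1,2-dioxane (C3 epimers), via silyl peroxyketal 17 (not isolated), via peroxycarbenium triflate 18 (not isolated)
Conditions: Me3SiOTf (2.2 equiv), 2,6-di-tert-butyl-4-methylpyridine (1.2 equiv), CH2Cl2, −78 °C; then Et2Zn (2 equiv), −78 °C
Reagents that add atoms: diethylzinc, CC[Zn]CC
Why: Proposed new method: silylation and ionisation of the tertiary peroxy hemiketal gives the C6 peroxycarbenium ion (the secondary methoxy acetal at C3 ionises much more slowly at −78 °C), and Et2Zn, expected to be too weak a nucleophile to attack the O–O bond at this temperature, should transfer ethyl along the axial trajectory of the half-chair with the C4 ethyl pseudo-equatorial (attack from the other face would meet the C4 substituent 1,3-diaxially or require a twist-boat), so the new ethyl ends axial and trans to the C4 ethyl with the side chain equatorial (6R); the closest known reactions are the Lewis-acid-mediated axial alkylation of cyclic α-acetoxy ethers by dialkylzincs and the trapping of peroxycarbenium ions by allylsilanes and silyl enol ethers.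

**Step 9**
Reactants: 19 (4S,6R)-4,6-diethyl-6-[(2S,4S)-4-ethyl-2-methylhex-5-en-1-yl]-3-methoxy-1,2-dioxane; 20 trimethylsilyl acetate
Product: 24 2-[(3S,4S,6R)-4,6-diethyl-6-[(2S,4S)-4-ethyl-2-methylhex-5-en-1-yl]-1,2-dioxan-3-yl]acetic acid, via ketene bis(trimethylsilyl) acetal 21 (not isolated), via peroxycarbenium triflate 22 (not isolated), via trimethylsilyl ester 23 (not isolated)
Conditions: 20, LiN(iPr)2, Me3SiCl, THF, −78 °C, then filter and exchange to CH2Cl2; add 19, Me3SiOTf (0.3 equiv), −78 to −40 °C; then H2O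
Reagents that add atoms: none
Why: Lewis-acid ionisation of the peroxy acetal to the C3 peroxycarbenium ion followed by Mukaiyama-type addition of the silyl ketene acetal (an established way to make cyclic-peroxide 3-acetic acids); the chair is held by the equatorial C4 ethyl and C6 side chain, so axial attack places the CH2CO2 group cis to the C4 ethyl (3S), and aqueous work-up frees the acid from its silyl ester.

**Step 10**
Reactants: 24 2-[(3S,4S,6R)-4,6-diethyl-6-[(2S,4S)-4-ethyl-2-methylhex-5-en-1-yl]-1,2-dioxan-3-yl]acetic acid; 25 but-3-en-2-one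
Product: 26 2-[(3S,4S,6R)-4,6-diethyl-6-[(2S,4S,5E)-4-ethyl-2-methyl-7-oxooct-5-en-1-yl]-1,2-dioxan-3-yl]acetic acid
Conditions: 25 (5 equiv), second-generation Hoveyda–Grubbs catalyst (C31H38Cl2N2ORu, 5 mol %), CH2Cl2, 40 °C
Reagents that add atoms: none
Why: Olefin cross-metathesis of the terminal alkene with excess methyl vinyl ketone gives the E-enone under thermodynamic control, and ruthenium alkylidenes tolerate dialkyl peroxides and free carboxylic acids; no stereocentre is affected.

**Compound list**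
1 | (R)-3-bromo-2-methylpropan-1-ol | BrC[C@H](C)CO | starting material
2 | (R)-(3-bromo-2-methylpropoxy)triethylsilane | BrC[C@H](C)CO[Si](CC)(CC)CC | intermediate
3 | (E)-1-bromopent-2-ene | BrC/C=C/CC | starting material
4 | (R)-[2-methyl-3-(triethylsilyloxy)propyl]magnesium bromide | Br[Mg]C[C@H](C)CO[Si](CC)(CC)CC | intermediate
5 | triethyl{[(2S,4S)-4-ethyl-2-methylhex-5-en-1-yl]oxy}silane | CC[C@H](C=C)C[C@H](C)CO[Si](CC)(CC)CC | intermediate
6 | (2S,4S)-4-ethyl-2-methylhex-5-en-1-ol | CC[C@H](C=C)C[C@H](C)CO | intermediate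
7 | (3S,5S)-3-ethyl-6-iodo-5-methylhex-1-ene | CC[C@H](C=C)C[C@H](C)CI | intermediate
8 | 3-ethylcyclobutan-1-one | CCC1CC(=O)C1 | starting material
9 | (S)-[(3-ethylcyclobut-1-en-1-yl)oxy]trimethylsilane | C[Si](C)(C)OC1=C[C@@H](CC)C1 | intermediate
10 | (2R,3S)-3-ethyl-2-(trimethylsilyloxy)cyclobutan-1-one | O=C1C[C@H](CC)[C@H]1O[Si](C)(C)C | intermediate
11 | (2R,3S)-3-ethyl-2-hydroxycyclobutan-1-one | O=C1C[C@H](CC)[C@H]1O | intermediate
12 | (2R,3S)-3-ethyl-2-methoxycyclobutan-1-one | O=C1C[C@H](CC)[C@H]1OC | intermediate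
13 | [(2R,4S)-4-ethyl-2-methylhex-5-en-1-yl]lithium | CC[C@H](C=C)C[C@H](C)C[Li] | intermediate
14 | (2R,3S)-3-ethyl-1-[(2S,4S)-4-ethyl-2-methylhex-5-en-1-yl]-2-methoxycyclobutan-1-ol (both C1 epimers) | CC[C@H](C=C)C[C@H](C)CC1(O)C[C@H](CC)[C@H]1OC | intermediate
15 | (2S,6S,8S)-2,8-diethyl-1-hydroperoxy-1-methoxy-6-methyldec-9-en-4-one (C1 epimers) | CC[C@H](C=C)C[C@H](C)CC(=O)C[C@H](CC)C(OC)OO | intermediate
16 | (4S)-4-ethyl-6-[(2S,4S)-4-ethyl-2-methylhex-5-en-1-yl]-3-methoxy-1,2-dioxan-6-ol (C3 and C6 epimers) | CC[C@H](C=C)C[C@H](C)CC1(O)C[C@H](CC)C(OC)OO1 | intermediate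
17 | {[(4S)-4-ethyl-6-[(2S,4S)-4-ethyl-2-methylhex-5-en-1-yl]-3-methoxy-1,2-dioxan-6-yl]oxy}trimethylsilane | CC[C@H](C=C)C[C@H](C)CC1(O[Si](C)(C)C)C[C@H](CC)C(OC)OO1 | intermediate
18 | (4S)-4-ethyl-6-[(2S,4S)-4-ethyl-2-methylhex-5-en-1-yl]-3-methoxy-1,2-dioxan-6-ylium trifluoromethanesulfonate (peroxycarbenium ion, C6=O+) | CC[C@H](C=C)C[C@H](C)CC1=[O+]OC(OC)[C@@H](CC)C1.[O-]S(=O)(=O)C(F)(F)F | intermediate
19 | (4S,6R)-4,6-diethyl-6-[(2S,4S)-4-ethyl-2-methylhex-5-en-1-yl]-3-methoxy-1,2-dioxane (C3 epimers) | CC[C@H](C=C)C[C@H](C)C[C@]1(CC)C[C@H](CC)C(OC)OO1 | intermediate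
20 | trimethylsilyl acetate | CC(=O)O[Si](C)(C)C | starting material
21 | 1,1-bis(trimethylsilyloxy)ethene | C=C(O[Si](C)(C)C)O[Si](C)(C)C | intermediate
22 | (4S,6R)-4,6-diethyl-6-[(2S,4S)-4-ethyl-2-methylhex-5-en-1-yl]-1,2-dioxan-3-ylium trifluoromethanesulfonate (peroxycarbenium ion, C3=O+) | CC[C@H](C=C)C[C@H](C)C[C@]1(CC)C[C@H](CC)C=[O+]O1.[O-]S(=O)(=O)C(F)(F)F | intermediate
23 | trimethylsilyl 2-[(3S,4S,6R)-4,6-diethyl-6-[(2S,4S)-4-ethyl-2-methylhex-5-en-1-yl]-1,2-dioxan-3-yl]acetate | CC[C@H](C=C)C[C@H](C)C[C@]1(CC)C[C@H](CC)[C@H](CC(=O)O[Si](C)(C)C)OO1 | intermediate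
24 | 2-[(3S,4S,6R)-4,6-diethyl-6-[(2S,4S)-4-ethyl-2-methylhex-5-en-1-yl]-1,2-dioxan-3-yl]acetic acid | CC[C@H](C=C)C[C@H](C)C[C@]1(CC)C[C@H](CC)[C@H](CC(=O)O)OO1 | intermediate
25 | but-3-en-2-one | CC(=O)C=C | starting material
26 | 2-[(3S,4S,6R)-4,6-diethyl-6-[(2S,4S,5E)-4-ethyl-2-methyl-7-oxooct-5-en-1-yl]-1,2-dioxan-3-yl]acetic acid | CC[C@H](/C=C/C(C)=O)C[C@H](C)C[C@]1(CC)C[C@H](CC)[C@H](CC(=O)O)OO1 | target

**Step count**
Total: 10 steps. Longest linear sequence: 8 steps (1, 2, 3, 6, 7, 8, 9, 10); steps 4 and 5 form the convergent branch.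

**Steps most likely to fail and their fallbacks**

Step 4 (desymmetrising enolisation and α-hydroxylation). The enantiomeric excess with a 3-alkyl substituent may be modest, and the α-ketol is strained. Fallback from 8 back to 11 by resolution instead of asymmetric deprotonation: LiN(iPr)2/Me3SiCl gives racemic [(3-ethylcyclobut-1-en-1-yl)oxy]trimethylsilane F1; dimethyldioxirane and then methanol give racemic trans-3-ethyl-2-hydroxycyclobutan-1-one F2; preparative HPLC on a cellulose tris(3,5-dimethylphenylcarbamate) phase delivers the (2R,3S) enantiomer, which is 11.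

Step 7 (oxidative ring expansion). The α-methoxy substituent is outside the usual substrate range, and the alkoxyl radical could also abstract hydrogen from the side chain. Fallback from 7 back to 16 without a cyclobutane: iodine–lithium exchange on 7 (t-BuLi, −78 °C) and acylation with N-methoxy-N-methylacrylamide give (5S,7S)-7-ethyl-5-methylnona-1,8-dien-3-one F3. Enamine-catalysed Michael addition of butanal (diphenylprolinol trimethylsilyl ether, the enantiomer giving 2S) sets C4 and gives (2S,6S,8S)-2,8-diethyl-6-methyl-4-oxodec-9-enal F4. HC(OMe)3/MeOH/pyridinium p-toluenesulfonate acetalises only the aldehyde to (3S,5S,9S)-9-(dimethoxymethyl)-3-ethyl-5-methylundec-1-en-7-one F5. Acid-catalysed exchange of one methoxy group for hydroperoxide (anhydrous H2O2 in Et2O, camphorsulfonic acid cat.) gives 15, which closes to 16.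

Step 8 (the proposed ethyl transfer to the peroxycarbenium ion). Et2Zn may reduce the peroxide, or the C3 acetal may ionise as well. Fallback from 16 back to 19 using known chemistry: ionise 16 as before (Me3SiOTf, hindered pyridine, −78 °C) but trap with trimethyl(vinyloxy)silane, a silyl enol ether of the kind known to add to peroxycarbenium ions, with the same axial selectivity. This gives 2-[(4S,6R)-4-ethyl-6-[(2S,4S)-4-ethyl-2-methylhex-5-en-1-yl]-3-methoxy-1,2-dioxan-6-yl]acetaldehyde F6. NaBH4 (MeOH, 0 °C) gives 2-[(4S,6R)-4-ethyl-6-[(2S,4S)-4-ethyl-2-methylhex-5-en-1-yl]-3-methoxy-1,2-dioxan-6-yl]ethan-1-ol F7. TsCl/pyridine gives 2-[(4S,6R)-4-ethyl-6-[(2S,4S)-4-ethyl-2-methylhex-5-en-1-yl]-3-methoxy-1,2-dioxan-6-yl]ethyl 4-methylbenzenesulfonate F8. NaBH4 in DMSO (60 °C) displaces the sulfonate by hydride to give 19.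

**Further compounds**
F1 | step 4 | racemic [(3-ethylcyclobut-1-en-1-yl)oxy]trimethylsilane | C[Si](C)(C)OC1=CC(CC)C1
F2 | step 4 | racemic trans-3-ethyl-2-hydroxycyclobutan-1-one | O=C1CC(CC)C1O
F3 | step 7 | (5S,7S)-7-ethyl-5-methylnona-1,8-dien-3-one | CC[C@H](C=C)C[C@H](C)CC(=O)C=C
F4 | step 7 | (2S,6S,8S)-2,8-diethyl-6-methyl-4-oxodec-9-enal | CC[C@H](C=C)C[C@H](C)CC(=O)C[C@H](CC)C=O
F5 | step 7 | (3S,5S,9S)-9-(dimethoxymethyl)-3-ethyl-5-methylundec-1-en-7-one | CC[C@H](C=C)C[C@H](C)CC(=O)C[C@H](CC)C(OC)OC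
F6 | step 8 | 2-[(4S,6R)-4-ethyl-6-[(2S,4S)-4-ethyl-2-methylhex-5-en-1-yl]-3-methoxy-1,2-dioxan-6-yl]acetaldehyde | CC[C@H](C=C)C[C@H](C)C[C@]1(CC=O)C[C@H](CC)C(OC)OO1
F7 | step 8 | 2-[(4S,6R)-4-ethyl-6-[(2S,4S)-4-ethyl-2-methylhex-5-en-1-yl]-3-methoxy-1,2-dioxan-6-yl]ethan-1-ol | CC[C@H](C=C)C[C@H](C)C[C@]1(CCO)C[C@H](CC)C(OC)OO1
F8 | step 8 | 2-[(4S,6R)-4-ethyl-6-[(2S,4S)-4-ethyl-2-methylhex-5-en-1-yl]-3-methoxy-1,2-dioxan-6-yl]ethyl 4-methylbenzenesulfonate | CC[C@H](C=C)C[C@H](C)C[C@]1(CCOS(=O)(=O)c2ccc(C)cc2)C[C@H](CC)C(OC)OO1
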